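**Plan**
1. Retrosynthesis: the fourteen O–CH3 bonds are cut first, then the three diaryl ether C–O bonds between rings E/F, D/E and C/D (Ullmann), which leaves a protected A–B–C trimer.
2. Ring B of the trimer (second ring from the 2,4,6-trihydroxyphenoxy end; hydroxyls on C1 and C3, oxygen to ring C on C2, oxygen to ring A on C5) is a masked 1,3,5-tricarbonyl chain and is cut at C6–C1 (Claisen) and C2–C3 (acylation).
3. C3–C6 map onto an (E)-3-aryloxybut-2-enoyl unit that already carries the ring A ether, and C1–C2 onto an aryloxymalonate that already carries the ring C ether. A second ester on C2 removes the acidic C2–H that would otherwise deactivate the acceptor ester, and is lost as dimethyl carbonate on aromatisation.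
4. Forward: rings A, C, D, E and F are bought as arenes. The two ethers of ring B are made by oxa-Michael addition and phenol alkylation, ring B is closed from the open chain, and the chain then grows C→D, D→E, E→F before global demethylation.
5. Stereochemistry: the target has no stereocentre. The only stereo-element on the way is the (E) enol ether double bond, set under thermodynamic control in the oxa-Michael step and erased when ring B aromatises.

Key step: step 7

Remark: the five arene building blocks, methyl but-2-ynoate and dimethyl 2-chloromalonate are taken as commercial.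

**Route**

Step 1
Reactants: 1 syringaldehyde
Product: 2 4-(benzyloxy)-3,5-dimethoxybenzaldehyde
Conditions: BnBr, K2CO3, DMF, 60 °C
Reagents that add atoms: benzyl bromide, BrCc1ccccc1
Why: Williamson ether synthesis, in which the phenoxide of 1 is alkylated by the reactive benzylic bromide to install the only hydrogenolysable protecting group of the route.

Step 2
Reactants: 2 4-(benzyloxy)-3,5-dimethoxybenzaldehyde
Product: 4 4-(benzyloxy)-3,5-dimethoxyphenol, via aryl formate 3 (not isolated)
Conditions: mCPBA, CH2Cl2, 0 → 23 °C; then K2CO3 (cat.), MeOH, 23 °C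
Reagents that add atoms: 3-chloroperoxybenzoic acid (mCPBA), OOC(=O)c1cccc(Cl)c1
Why: Baeyer–Villiger (Dakin-type) oxidation, in which the electron-rich trialkoxyaryl group migrates in preference to hydrogen to give formate 3, which mild methanolysis cleaves without touching the benzyl ether.

Step 3
Reactants: 4 4-(benzyloxy)-3,5-dimethoxyphenol; 5 dimethyl 2-chloropropanedioate
Product: 6 dimethyl 2-[4-(benzyloxy)-3,5-dimethoxyphenoxy]propanedioate
Conditions: K2CO3, acetone, reflux
Reagents that add atoms: none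
Why: Williamson-type SN2 displacement of the doubly carbonyl-activated chloride by the unhindered phenoxide of 4, the standard route to aryloxymalonates.

Step 4
Reactants: 7 2,4,6-trimethoxyphenol; 8 methyl but-2-ynoate
Product: 9 methyl (E)-3-(2,4,6-trimethoxyphenoxy)but-2-enoate
Conditions: K2CO3 (0.5 equiv), DMF, 90 °C
Reagents that add atoms: none
Why: base-catalysed oxa-Michael addition of the phenoxide to the alkynoate, reversible under these conditions so that the product should settle in the more stable (E) isomer with the aryloxy group trans to the ester.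

Step 5
Reactants: 9 methyl (E)-3-(2,4,6-trimethoxyphenoxy)but-2-enoate
Product: 10 (E)-3-(2,4,6-trimethoxyphenoxy)but-2-enoic acid
Conditions: LiOH·H2O, THF/MeOH/H2O, 50 °C; then 1 M HCl to pH 3, 0 °C
Reagents that add atoms: lithium hydroxide, [Li+].[OH-]
Why: saponification of the vinylogous carbonate ester, as is routine for 3-aryloxycrotonates, with cold and brief acidification to keep the aryl enol ether intact.

Step 6
Reactants: 10 (E)-3-(2,4,6-trimethoxyphenoxy)but-2-enoic acid; 6 dimethyl 2-[4-(benzyloxy)-3,5-dimethoxyphenoxy]propanedioate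
Product: 12 dimethyl 2-[4-(benzyloxy)-3,5-dimethoxyphenoxy]-2-[(E)-3-(2,4,6-trimethoxyphenoxy)but-2-enoyl]propanedioate, via acid chloride 11 (not isolated)
Conditions: 10, (COCl)2, DMF (cat.), CH2Cl2, 0 → 23 °C, evaporate; then 6, NaH, THF, 0 °C, add crude 11, 0 → 23 °C
Reagents that add atoms: none
Why: acid chloride formation (ring A has no free ortho position, so no chromone can form) followed by C-acylation of the sodium malonate enolate, the reaction type used to acylate acetamidomalonates and alkylmalonates with acid chlorides.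

Step 7
Reactants: 12 dimethyl 2-[4-(benzyloxy)-3,5-dimethoxyphenoxy]-2-[(E)-3-(2,4,6-trimethoxyphenoxy)but-2-enoyl]propanedioate
Product: 14 2-[4-(benzyloxy)-3,5-dimethoxyphenoxy]-5-(2,4,6-trimethoxyphenoxy)benzene-1,3-diol, via cyclised diketo ester 13 (not isolated)
Conditions: LiN(SiMe3)2 (2.5 equiv), THF (0.02 M), −78 → 23 °C; then MeOH, 23 °C; 1 M HCl
Reagents that add atoms: none
Why: Proposed new method: LiN(SiMe3)2 removes a proton from the vinylogous methyl group C6 of the 3-aryloxy enone (the only acidic C–H, since C2 is quaternary), and once the C3=C4 bond of the dienolate has equilibrated on warming (rotation through its ketone/allyl-anion resonance form or reprotonation at C4) the terminal carbon C6 attacks one of the two equivalent malonate ester carbonyls, forming C6–C1 and expelling methoxide to give 13. Lithium methoxide, topped up by the methanol quench, then attacks the remaining ester of the non-enolisable 2,2-disubstituted 1,3-dione 13, and the C2–CO2Me bond breaks in a retro-Claisen sense because the leaving carbanion is the resorcinolate of 14, so the sequence should end irreversibly in the aromatic ring. The closest known reaction types are the intramolecular Claisen condensation of methyl ketone enolates onto malonate esters (dimedone-type synthesis of cyclohexane-1,3-diones), gamma-deprotonation of 3-alkoxy enones and alkoxide-induced dealkoxycarbonylation of 2-acyl beta-keto esters; their combination on a 2-acyl-2-aryloxymalonate is new. Ring B closes in a 6-(enolendo)-exo-trig mode. No stereocentre remains in 14 (13 is racemic and its centre disappears on aromatisation). The step needs gamma- over alpha-attack of the dienolate and ring closure over deacylation: attack through C4 would give a four-membered ring, the aryl enol ether oxygen on C5 cannot lactonise to a pyrone, and the hindered amide base should not add to the tricarbonyl unit.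

Step 8
Reactants: 14 2-[4-(benzyloxy)-3,5-dimethoxyphenoxy]-5-(2,4,6-trimethoxyphenoxy)benzene-1,3-diol
Product: 15 2-(benzyloxy)-5-[2,6-dimethoxy-4-(2,4,6-trimethoxyphenoxy)phenoxy]-1,3-dimethoxybenzene
Conditions: Me2SO4, K2CO3, acetone, reflux
Reagents that add atoms: dimethyl sulfate, COS(=O)(=O)OC
Why: Williamson O-methylation of the two ring B phenols with a hard electrophile and a weak base, which favours O- over C-alkylation of the electron-rich ring.

Step 9
Reactants: 15 2-(benzyloxy)-5-[2,6-dimethoxy-4-(2,4,6-trimethoxyphenoxy)phenoxy]-1,3-dimethoxybenzene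
Product: 16 4-[2,6-dimethoxy-4-(2,4,6-trimethoxyphenoxy)phenoxy]-2,6-dimethoxyphenol
Conditions: H2 (1 atm), Pd/C, EtOAc/MeOH, 23 °C
Reagents that add atoms: none
Why: catalytic hydrogenolysis of the benzyl ether, which leaves methyl and diaryl ethers untouched and frees the ring C phenol.

Step 10
Reactants: 17 4-bromo-2,6-dimethoxyphenol
Product: 18 2-(benzyloxy)-5-bromo-1,3-dimethoxybenzene
Conditions: BnBr, K2CO3, DMF, 60 °C
Reagents that add atoms: benzyl bromide, BrCc1ccccc1
Why: Williamson ether synthesis, which masks the phenol so that the bromide cannot couple with itself in the Ullmann steps.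

Step 11
Reactants: 16 4-[2,6-dimethoxy-4-(2,4,6-trimethoxyphenoxy)phenoxy]-2,6-dimethoxyphenol; 18 2-(benzyloxy)-5-bromo-1,3-dimethoxybenzene
Product: 19 2-(benzyloxy)-5-{4-[2,6-dimethoxy-4-(2,4,6-trimethoxyphenoxy)phenoxy]-2,6-dimethoxyphenoxy}-1,3-dimethoxybenzene
Conditions: CuI (10 mol %), picolinic acid (20 mol %), K3PO4, DMSO, 100 °C, argon
Reagents that add atoms: none
Why: ligand-accelerated Ullmann diaryl ether synthesis, a catalyst system suited to di-ortho-substituted phenols and electron-rich aryl bromides.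

Step 12
Reactants: 19 2-(benzyloxy)-5-{4-[2,6-dimethoxy-4-(2,4,6-trimethoxyphenoxy)phenoxy]-2,6-dimethoxyphenoxy}-1,3-dimethoxybenzene
Product: 20 4-{4-[2,6-dimethoxy-4-(2,4,6-trimethoxyphenoxy)phenoxy]-2,6-dimethoxyphenoxy}-2,6-dimethoxyphenol
Conditions: H2 (1 atm), Pd/C, EtOAc/MeOH, 23 °C
Reagents that add atoms: none
Why: catalytic hydrogenolysis of the single benzyl ether, as in step 9, frees the ring D phenol.

Step 13
Reactants: 20 4-{4-[2,6-dimethoxy-4-(2,4,6-trimethoxyphenoxy)phenoxy]-2,6-dimethoxyphenoxy}-2,6-dimethoxyphenol; 18 2-(benzyloxy)-5-bromo-1,3-dimethoxybenzene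
Product: 21 2-(benzyloxy)-5-(4-{4-[2,6-dimethoxy-4-(2,4,6-trimethoxyphenoxy)phenoxy]-2,6-dimethoxyphenoxy}-2,6-dimethoxyphenoxy)-1,3-dimethoxybenzene
Conditions: CuI (10 mol %), picolinic acid (20 mol %), K3PO4, DMSO, 100 °C, argon
Reagents that add atoms: none
Why: Ullmann diaryl ether synthesis on the same phenol and bromide types as in step 11.

Step 14
Reactants: 21 2-(benzyloxy)-5-(4-{4-[2,6-dimethoxy-4-(2,4,6-trimethoxyphenoxy)phenoxy]-2,6-dimethoxyphenoxy}-2,6-dimethoxyphenoxy)-1,3-dimethoxybenzene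
Product: 22 4-(4-{4-[2,6-dimethoxy-4-(2,4,6-trimethoxyphenoxy)phenoxy]-2,6-dimethoxyphenoxy}-2,6-dimethoxyphenoxy)-2,6-dimethoxyphenol
Conditions: H2 (1 atm), Pd/C, EtOAc/MeOH, 23 °C
Reagents that add atoms: none
Why: catalytic hydrogenolysis of the benzyl ether frees the ring E phenol.

Step 15
Reactants: 22 4-(4-{4-[2,6-dimethoxy-4-(2,4,6-trimethoxyphenoxy)phenoxy]-2,6-dimethoxyphenoxy}-2,6-dimethoxyphenoxy)-2,6-dimethoxyphenol; 23 5-bromo-1,2,3-trimethoxybenzene
Product: 24 5-[4-(4-{4-[2,6-dimethoxy-4-(2,4,6-trimethoxyphenoxy)phenoxy]-2,6-dimethoxyphenoxy}-2,6-dimethoxyphenoxy)-2,6-dimethoxyphenoxy]-1,2,3-trimethoxybenzene (tetradeca-O-methyl ether of the target)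
Conditions: CuI (20 mol %), picolinic acid (40 mol %), K3PO4, DMSO, 110 °C, argon
Reagents that add atoms: none
Why: Ullmann diaryl ether synthesis, here with the unfunctionalised ring F bromide used in excess.

Step 16
Reactants: 24 tetradeca-O-methyl ether of the target
Product: 25 5-[4-(4-{4-[2,6-dihydroxy-4-(2,4,6-trihydroxyphenoxy)phenoxy]-2,6-dihydroxyphenoxy}-2,6-dihydroxyphenoxy)-2,6-dihydroxyphenoxy]benzene-1,2,3-triol (target)
Conditions: BBr3 (about 3 equiv per OMe), CH2Cl2, −78 → 23 °C, argon; then H2O, 0 °C; Sephadex LH-20 under argon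
Reagents that add atoms: none
Why: Lewis acid cleavage of aryl methyl ethers by BBr3 (bromide attacks the methyl group of the O-boron complex), which does not break diaryl ether bonds.

**Compound list**
1 | syringaldehyde | COc1cc(C=O)cc(OC)c1O | starting material
2 | 4-(benzyloxy)-3,5-dimethoxybenzaldehyde | COc1cc(C=O)cc(OC)c1OCc1ccccc1 | intermediate
3 | 4-(benzyloxy)-3,5-dimethoxyphenyl formate | COc1cc(OC=O)cc(OC)c1OCc1ccccc1 | intermediate
4 | 4-(benzyloxy)-3,5-dimethoxyphenol | COc1cc(O)cc(OC)c1OCc1ccccc1 | intermediate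
5 | dimethyl 2-chloropropanedioate | COC(=O)C(Cl)C(=O)OC | starting material
6 | dimethyl 2-[4-(benzyloxy)-3,5-dimethoxyphenoxy]propanedioate | COC(=O)C(Oc1cc(OC)c(OCc2ccccc2)c(OC)c1)C(=O)OC | intermediate
7 | 2,4,6-trimethoxyphenol | COc1cc(OC)c(O)c(OC)c1 | starting material
8 | methyl but-2-ynoate | CC#CC(=O)OC | starting material
9 | methyl (E)-3-(2,4,6-trimethoxyphenoxy)but-2-enoate | C/C(Oc1c(OC)cc(OC)cc1OC)=C\C(=O)OC | intermediate
10 | (E)-3-(2,4,6-trimethoxyphenoxy)but-2-enoic acid | C/C(Oc1c(OC)cc(OC)cc1OC)=C\C(=O)O | intermediate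
11 | (E)-3-(2,4,6-trimethoxyphenoxy)but-2-enoyl chloride | C/C(Oc1c(OC)cc(OC)cc1OC)=C\C(Cl)=O | intermediate
12 | dimethyl 2-[4-(benzyloxy)-3,5-dimethoxyphenoxy]-2-[(E)-3-(2,4,6-trimethoxyphenoxy)but-2-enoyl]propanedioate | C/C(Oc1c(OC)cc(OC)cc1OC)=C\C(=O)C(Oc1cc(OC)c(OCc2ccccc2)c(OC)c1)(C(=O)OC)C(=O)OC | intermediate
13 | methyl 1-[4-(benzyloxy)-3,5-dimethoxyphenoxy]-2,6-dioxo-4-(2,4,6-trimethoxyphenoxy)cyclohex-3-ene-1-carboxylate (racemic) | COC(=O)C1(Oc2cc(OC)c(OCc3ccccc3)c(OC)c2)C(=O)CC(Oc2c(OC)cc(OC)cc2OC)=CC1=O | intermediate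
14 | 2-[4-(benzyloxy)-3,5-dimethoxyphenoxy]-5-(2,4,6-trimethoxyphenoxy)benzene-1,3-diol | COc1cc(OC)c(Oc2cc(O)c(Oc3cc(OC)c(OCc4ccccc4)c(OC)c3)c(O)c2)c(OC)c1 | intermediate
15 | 2-(benzyloxy)-5-[2,6-dimethoxy-4-(2,4,6-trimethoxyphenoxy)phenoxy]-1,3-dimethoxybenzene | COc1cc(OC)c(Oc2cc(OC)c(Oc3cc(OC)c(OCc4ccccc4)c(OC)c3)c(OC)c2)c(OC)c1 | intermediate
16 | 4-[2,6-dimethoxy-4-(2,4,6-trimethoxyphenoxy)phenoxy]-2,6-dimethoxyphenol | COc1cc(OC)c(Oc2cc(OC)c(Oc3cc(OC)c(O)c(OC)c3)c(OC)c2)c(OC)c1 | intermediate
17 | 4-bromo-2,6-dimethoxyphenol | COc1cc(Br)cc(OC)c1O | starting material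
18 | 2-(benzyloxy)-5-bromo-1,3-dimethoxybenzene | COc1cc(Br)cc(OC)c1OCc1ccccc1 | intermediate
19 | 2-(benzyloxy)-5-{4-[2,6-dimethoxy-4-(2,4,6-trimethoxyphenoxy)phenoxy]-2,6-dimethoxyphenoxy}-1,3-dimethoxybenzene | COc1cc(OC)c(Oc2cc(OC)c(Oc3cc(OC)c(Oc4cc(OC)c(OCc5ccccc5)c(OC)c4)c(OC)c3)c(OC)c2)c(OC)c1 | intermediate
20 | 4-{4-[2,6-dimethoxy-4-(2,4,6-trimethoxyphenoxy)phenoxy]-2,6-dimethoxyphenoxy}-2,6-dimethoxyphenol | COc1cc(OC)c(Oc2cc(OC)c(Oc3cc(OC)c(Oc4cc(OC)c(O)c(OC)c4)c(OC)c3)c(OC)c2)c(OC)c1 | intermediate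
21 | 2-(benzyloxy)-5-(4-{4-[2,6-dimethoxy-4-(2,4,6-trimethoxyphenoxy)phenoxy]-2,6-dimethoxyphenoxy}-2,6-dimethoxyphenoxy)-1,3-dimethoxybenzene | COc1cc(OC)c(Oc2cc(OC)c(Oc3cc(OC)c(Oc4cc(OC)c(Oc5cc(OC)c(OCc6ccccc6)c(OC)c5)c(OC)c4)c(OC)c3)c(OC)c2)c(OC)c1 | intermediate
22 | 4-(4-{4-[2,6-dimethoxy-4-(2,4,6-trimethoxyphenoxy)phenoxy]-2,6-dimethoxyphenoxy}-2,6-dimethoxyphenoxy)-2,6-dimethoxyphenol | COc1cc(OC)c(Oc2cc(OC)c(Oc3cc(OC)c(Oc4cc(OC)c(Oc5cc(OC)c(O)c(OC)c5)c(OC)c4)c(OC)c3)c(OC)c2)c(OC)c1 | intermediate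
23 | 5-bromo-1,2,3-trimethoxybenzene | COc1cc(Br)cc(OC)c1OC | starting material
24 | 5-[4-(4-{4-[2,6-dimethoxy-4-(2,4,6-trimethoxyphenoxy)phenoxy]-2,6-dimethoxyphenoxy}-2,6-dimethoxyphenoxy)-2,6-dimethoxyphenoxy]-1,2,3-trimethoxybenzene | COc1cc(OC)c(Oc2cc(OC)c(Oc3cc(OC)c(Oc4cc(OC)c(Oc5cc(OC)c(Oc6cc(OC)c(OC)c(OC)c6)c(OC)c5)c(OC)c4)c(OC)c3)c(OC)c2)c(OC)c1 | intermediate
25 | 5-[4-(4-{4-[2,6-dihydroxy-4-(2,4,6-trihydroxyphenoxy)phenoxy]-2,6-dihydroxyphenoxy}-2,6-dihydroxyphenoxy)-2,6-dihydroxyphenoxy]benzene-1,2,3-triol | Oc1cc(O)c(Oc2cc(O)c(Oc3cc(O)c(Oc4cc(O)c(Oc5cc(O)c(Oc6cc(O)c(O)c(O)c6)c(O)c5)c(O)c4)c(O)c3)c(O)c2)c(O)c1 | target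

**Totals**
Total step count: 16. Longest linear sequence: 13 steps (1, 2, 3, 6, 7, 8, 9, 11, 12, 13, 14, 15, 16).

**Steps most likely to fail**

Step 7 (Proposed new method). The dienolate may not reach the folded geometry needed for closure before methoxide or amide cleaves the crowded tricarbonyl unit (retro-Claisen deacylation), so that fragmentation outruns ring formation. The fallback uses only known chemistry and makes no ring. It sets out from 7 and 18: CuI/picolinic acid/K3PO4 coupling in DMSO should give 2-(benzyloxy)-1,3-dimethoxy-5-(2,4,6-trimethoxyphenoxy)benzene F1. Hydrogenolysis (H2, Pd/C) would give 2,6-dimethoxy-4-(2,4,6-trimethoxyphenoxy)phenol F2. A second Ullmann coupling of F2 with 18 rejoins the route at 15.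

Step 6. The hindered malonate enolate may be acylated on oxygen, or react only slowly with the donor-deactivated acid chloride, and the crowded product may lose its acyl group on work-up. The fallback forms the ring A ether last. It sets out from 6 and commercial but-2-ynoic acid, which oxalyl chloride converts into but-2-ynoyl chloride F3. This smaller, more electrophilic chloride acylates the sodium enolate of 6 to give dimethyl 2-[4-(benzyloxy)-3,5-dimethoxyphenoxy]-2-(but-2-ynoyl)propanedioate F4. DABCO-catalysed oxa-Michael addition of 7 to the activated ynone then returns to the route at 12. Either enol ether geometry is acceptable there, because the C4–C5 bond rotates freely in the dienolate of step 7.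

Step 16. Cleavage of fourteen methyl ethers may stop short, and the free polyphenol may be lost to air oxidation during aqueous work-up and chromatography. The fallback isolates the product through a stable derivative. It sets out from 24: after the BBr3 cleavage the crude phenol is acetylated in the same flask (Ac2O, pyridine, DMAP) to the tetradecaacetate of the target F5. F5 can be purified on silica, where under-cleaved material should separate and can be recycled. Acid methanolysis under argon (HCl generated from AcCl in degassed MeOH) then comes back at 25.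

**Further compounds**
F1 | step 7 | 2-(benzyloxy)-1,3-dimethoxy-5-(2,4,6-trimethoxyphenoxy)benzene | COc1cc(OC)c(Oc2cc(OC)c(OCc3ccccc3)c(OC)c2)c(OC)c1
F2 | step 7 | 2,6-dimethoxy-4-(2,4,6-trimethoxyphenoxy)phenol | COc1cc(OC)c(Oc2cc(OC)c(O)c(OC)c2)c(OC)c1
F3 | step 6 | but-2-ynoyl chloride | CC#CC(Cl)=O
F4 | step 6 | dimethyl 2-[4-(benzyloxy)-3,5-dimethoxyphenoxy]-2-(but-2-ynoyl)propanedioate | CC#CC(=O)C(Oc1cc(OC)c(OCc2ccccc2)c(OC)c1)(C(=O)OC)C(=O)OC
F5 | step 16 | tetradecaacetate of the target | CC(=O)Oc1cc(OC(C)=O)c(Oc2cc(OC(C)=O)c(Oc3cc(OC(C)=O)c(Oc4cc(OC(C)=O)c(Oc5cc(OC(C)=O)c(Oc6cc(OC(C)=O)c(OC(C)=O)c(OC(C)=O)c6)c(OC(C)=O)c5)c(OC(C)=O)c4)c(OC(C)=O)c3)c(OC(C)=O)c2)c(OC(C)=O)c1
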